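**Remark on the chemistry (assumption).** On this palindromic chain the two @@ descriptors correspond to (2S,3R). Because C2 and C3 carry the same four substituents, this is the meso diastereomer, and the route is aimed at this achiral compound. Compounds 1 and 4 and benzyl bromide are taken as commercially available.

## Analysis of the target

The target 12 (C30H26O8) is an acyclic butane-1,4-dione. C1 and C4 are aryl ketone carbons bearing 2,4-dihydroxyphenyl rings (ring A on C1, ring D on C4). C2 and C3 each carry a 4-hydroxybenzyl group (ring B on the C2 side, ring C on the C3 side). The molecule consists of two identical C15 dihydrochalcone halves joined through the C2–C3 bond. Both ends of that bond are α-carbons of a ketone, so they have the same native (nucleophilic) polarity; this is the feature the strategy is built on. C2 and C3 are the only stereocenters, they are adjacent, and they are mirror-related (meso), so no absolute control is needed, only meso versus racemic. Both stereocenters are tertiary α-keto methines and epimerize with base or acid. That is a hazard late in the route and also a handle for equilibration. The six phenols are electron-rich and acidic, and a 1,4-diketone can cyclodehydrate under acid to a furan (Paal–Knorr), which would erase both stereocenters, so the end-game must be neutral. The difficulty is therefore twofold: a hindered bond between two secondary carbons that each carry benzylic β-hydrogens (elimination to a chalcone is always open), and a single diastereomer in an open chain with no controlling element.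

## Retrosynthetic reasoning

**12 to 11.** The six O–H bonds are traced back to six O–benzyl bonds. Benzyl is chosen because one neutral hydrogenolysis removes all six without acid or base, so neither epimerization at C2/C3 nor furan formation is invited. The same group survives strong amide base and a copper oxidant.

**11 to 9.** No bond is cut here; this is a stereochemical disconnection. Meso 11 is traced to the mixture of meso and racemic diastereomers 9. The forward step must interconvert the two forms through enolate 10 and let only the meso form leave solution, so that whatever ratio the coupling delivers converges on one isomer.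

**9 to two molecules of 7 (through enolate 8).** The C2–C3 bond is cut. It is the only bond whose scission gives two identical fragments, removes both stereocenters at once and halves the carbon count (C30 skeleton to C15). A cut at C1–C2 or at C2–CH2 would keep one stereocenter in each fragment and break the symmetry. The forward reaction has to join two nucleophilic α-carbons, which calls for one-electron oxidation of enolate 8.

**7 to 6, and 6 to 3 plus 4 (through aldol 5).** The saturated C2–CH2 link is traced to the enone C=C of chalcone 6. That bond is cut between the future C2 and the future benzylic carbon, giving methyl ketone 3 and the non-enolizable aldehyde 4. The forward condensation is unambiguous because only 3 can form an enolate, and the alkene geometry is irrelevant since it is hydrogenated.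

**3 to 1 (through 2).** Two O–benzyl bonds are cut, leading back to commercial 1.

## Alternatives that were turned down

Alternative 1: The textbook polar construction of a 1,4-diketone cuts the same C2–C3 bond into an electrophile and a nucleophile. The forward step is alkylation of enolate 8 with the α-bromoketone A1, 2-bromo-1-[2,4-bis(benzyloxy)phenyl]-3-[4-(benzyloxy)phenyl]propan-1-one, made from 7 by α-bromination. It was turned down for four reasons.
- A1 is a secondary bromide with acidic benzylic β-hydrogens, so the basic enolate should eliminate HBr to the conjugated chalcone 6 faster than it substitutes.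
- SN2 at a secondary α-carbon by a trisubstituted enolate is slow, and attack at the carbonyl (epoxide formation) competes.
- It costs one more step than direct oxidative coupling.
- It gives no better control of the C2/C3 relationship.

Alternative 2: A C1–C2 disconnection by polarity reversal at the acyl carbon. The forward step is a carbene-catalysed Stetter addition of 2,4-bis(benzyloxy)benzaldehyde A2 to the enone A3, (E)-1-[2,4-bis(benzyloxy)phenyl]-2-[4-(benzyloxy)benzyl]-4-[4-(benzyloxy)phenyl]but-2-en-1-one, which would give 9. It was turned down for four reasons.
- A3 needs several steps of its own, and under the basic conditions its C=C bond should migrate into conjugation with ring C, which moves the acceptor carbon.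
- Intermolecular Stetter additions to α,β-disubstituted acyclic enones are poor.
- The electron-rich, ortho-alkoxy aldehyde A2 is a weak acyl-anion donor.
- C2 would be set by an uncontrolled enolate protonation, so the diastereomer problem remains while the symmetry of the target goes unused.

Alternative 3: A stereospecific route that cuts the ring A–C1 and ring D–C4 bonds.
- Forward sequence: cis-hydrogenation of 3,4-bis(4-methoxybenzyl)furan-2,5-dione A4 to the cis (meso) anhydride A5, then twofold Friedel–Crafts acylation of a resorcinol diether to the hexamethyl ether A6, then sixfold O-demethylation to 12.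
- Attraction: the meso relationship is set by syn addition of hydrogen.
- Protecting-group problem: hydrogenating a tetrasubstituted alkene rules out benzyl ethers. The methyl ethers of A6 then need a strong Lewis acid for removal, which exposes a 1,4-diketone to Paal–Knorr furan formation and acid epimerization.
- Stereochemical problem: the aryl ketone bonds are made after the stereocenters exist, under Lewis acid and through enolizable acyl intermediates, so drift to the more stable trans series is likely.
- Step economy: A4 itself needs three to four steps, so the route is longer by at least two steps.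

Key step: step 4

## Route

Step 1
Reactants: 1 2,4-dihydroxyacetophenone
Product: 3 2,4-bis(benzyloxy)acetophenone, via 4-(benzyloxy)-2-hydroxyacetophenone 2 (not isolated)
Conditions: BnBr (2.5 equiv), K2CO3 (3 equiv), DMF, 80 °C
Reagents that add atoms: benzyl bromide, BrCc1ccccc1
Why: Twofold Williamson ether synthesis; the more acidic, non-chelated 4-OH should react first (2), and the hydrogen-bonded 2-OH follows with excess reagent and heat in DMF.

Step 2
Reactants: 3 2,4-bis(benzyloxy)acetophenone; 4 4-(benzyloxy)benzaldehyde
Product: 6 (E)-1-[2,4-bis(benzyloxy)phenyl]-3-[4-(benzyloxy)phenyl]prop-2-en-1-one, via aldol adduct 5 (not isolated)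
Conditions: KOH (aq.), EtOH/THF, 20 °C
Reagents that add atoms: none
Why: Claisen–Schmidt condensation; aldehyde 4 has no α-hydrogen, so only 3 can form an enolate, and aldol 5 should lose water by E1cB to the thermodynamic (E)-enone. With the ring A 2-oxygen benzylated, no flavanone can form.

Step 3
Reactants: 6 (E)-1-[2,4-bis(benzyloxy)phenyl]-3-[4-(benzyloxy)phenyl]prop-2-en-1-one
Product: 7 1-[2,4-bis(benzyloxy)phenyl]-3-[4-(benzyloxy)phenyl]propan-1-one
Conditions: H2 (4 bar), RhCl(PPh3)3 (3 mol%), toluene/EtOH, 40 °C
Reagents that add atoms: none
Why: Homogeneous hydrogenation with RhCl(PPh3)3 should saturate the disubstituted enone C=C bond; unlike heterogeneous palladium it neither cleaves aryl benzyl ethers nor reduces aryl ketones.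

Step 4
Reactants: 7 1-[2,4-bis(benzyloxy)phenyl]-3-[4-(benzyloxy)phenyl]propan-1-one (two molecules)
Product: 9 1,4-bis[2,4-bis(benzyloxy)phenyl]-2,3-bis[4-(benzyloxy)benzyl]butane-1,4-dione as a mixture of the meso and the racemic diastereomer, via lithium (Z)-enolate 8 (not isolated)
Conditions: LiN(iPr)2 (1.05 equiv), THF, −78 °C; then anhydrous CuCl2 (1.1 equiv) in DMF, −78 °C to 0 °C
Reagents that add atoms: none
Why: Oxidative homocoupling of a ketone enolate: lithium diisopropylamide can deprotonate 7 only at the future C2, because the other flank of the carbonyl is ring A, and should give the (Z)-enolate 8. Divalent copper then removes one electron per enolate (becoming monovalent copper), and two α-carbon units join at carbon, either as two α-keto radicals or as radical plus enolate followed by a second one-electron oxidation, to form the C2–C3 bond. The closest known reaction type is the CuCl2-mediated dimerization of lithium enolates of alkyl aryl ketones and of 3-arylpropanoyl enolates to 2,3-dibenzylsuccinic derivatives. No ring is closed. Both stereocenters, C2 and C3, are created here, and no element of 7 controls their relationship, so a mixture of meso and racemic forms is expected; this is accepted because both centers are enolizable and are funnelled to meso in step 5. The step needs C–C rather than C–O coupling, which the carbon-centred spin density of an aryl ketone enolate radical should secure. It also needs coupling to outrun α-chlorination and loss of HCl to chalcone 6, which is addressed by the low temperature, the absence of excess base and fast addition of the oxidant to the preformed enolate. The benzyl ethers are inert to both reagents, and the step assembles all 30 skeleton carbons from a 15-carbon precursor.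

Step 5
Reactants: 9 1,4-bis[2,4-bis(benzyloxy)phenyl]-2,3-bis[4-(benzyloxy)benzyl]butane-1,4-dione (diastereomer mixture)
Product: 11 meso-(2R,3S)-1,4-bis[2,4-bis(benzyloxy)phenyl]-2,3-bis[4-(benzyloxy)benzyl]butane-1,4-dione, via sodium enolate 10 (not isolated)
Conditions: NaOEt (0.2 equiv), EtOH/toluene, N2, 50 °C, then slow cooling to 0 °C with seeding; filtration
Reagents that add atoms: none
Why: Base-mediated epimerization of ketone α-stereocenters coupled to crystallization (crystallization-induced diastereomer transformation): catalytic ethoxide reversibly forms enolate 10, so meso and racemic forms interconvert in solution while the meso form should leave as a solid. The meso form is expected to be the less soluble one, as is the rule for 2,3-disubstituted 1,4-diaryl-1,4-diketones, because it can pack in a centrosymmetric antiperiplanar conformation. C2 and C3 are thereby fixed together, and 9 offers no other base-labile path (no retro-aldol, no ring closure, inert aryl benzyl ethers).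

Step 6
Reactants: 11 meso-(2R,3S)-1,4-bis[2,4-bis(benzyloxy)phenyl]-2,3-bis[4-(benzyloxy)benzyl]butane-1,4-dione
Product: 12 meso-(2R,3S)-1,4-bis(2,4-dihydroxyphenyl)-2,3-bis(4-hydroxybenzyl)butane-1,4-dione (target)
Conditions: H2 (1 atm), Pd/C (palladium on carbon, 10 wt%), THF/MeOH, 20 °C
Reagents that add atoms: none
Why: Hydrogenolysis of six aryl benzyl ethers under neutral conditions; the aryl ketones are deactivated towards reduction by their ortho- and para-oxygen donors, and the absence of acid and base should prevent epimerization at C2/C3 and Paal–Knorr furan formation. The reaction is stopped when hydrogen uptake ends.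

## Compound list

1 | 2,4-dihydroxyacetophenone | CC(=O)c1ccc(O)cc1O | starting material
2 | 4-(benzyloxy)-2-hydroxyacetophenone | CC(=O)c1ccc(OCc2ccccc2)cc1O | intermediate (not isolated)
3 | 2,4-bis(benzyloxy)acetophenone | CC(=O)c1ccc(OCc2ccccc2)cc1OCc1ccccc1 | intermediate
4 | 4-(benzyloxy)benzaldehyde | O=Cc1ccc(OCc2ccccc2)cc1 | starting material
5 | 1-[2,4-bis(benzyloxy)phenyl]-3-[4-(benzyloxy)phenyl]-3-hydroxypropan-1-one (racemic aldol adduct) | O=C(CC(O)c1ccc(OCc2ccccc2)cc1)c1ccc(OCc2ccccc2)cc1OCc1ccccc1 | intermediate (not isolated)
6 | (E)-1-[2,4-bis(benzyloxy)phenyl]-3-[4-(benzyloxy)phenyl]prop-2-en-1-one | O=C(/C=C/c1ccc(OCc2ccccc2)cc1)c1ccc(OCc2ccccc2)cc1OCc1ccccc1 | intermediate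
7 | 1-[2,4-bis(benzyloxy)phenyl]-3-[4-(benzyloxy)phenyl]propan-1-one | O=C(CCc1ccc(OCc2ccccc2)cc1)c1ccc(OCc2ccccc2)cc1OCc1ccccc1 | intermediate
8 | lithium (Z)-enolate of 7 | [Li]O/C(=C\Cc1ccc(OCc2ccccc2)cc1)c1ccc(OCc2ccccc2)cc1OCc1ccccc1 | intermediate (not isolated)
9 | 1,4-bis[2,4-bis(benzyloxy)phenyl]-2,3-bis[4-(benzyloxy)benzyl]butane-1,4-dione, mixture of meso and racemic diastereomers | O=C(c1ccc(OCc2ccccc2)cc1OCc1ccccc1)C(Cc1ccc(OCc2ccccc2)cc1)C(Cc1ccc(OCc2ccccc2)cc1)C(=O)c1ccc(OCc2ccccc2)cc1OCc1ccccc1 | intermediate
10 | sodium mono-enolate of 9 (remaining stereocenter of either configuration, enolate geometry not fixed) | [Na]OC(=C(Cc1ccc(OCc2ccccc2)cc1)C(Cc1ccc(OCc2ccccc2)cc1)C(=O)c1ccc(OCc2ccccc2)cc1OCc1ccccc1)c1ccc(OCc2ccccc2)cc1OCc1ccccc1 | intermediate (not isolated)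
11 | meso-(2R,3S)-1,4-bis[2,4-bis(benzyloxy)phenyl]-2,3-bis[4-(benzyloxy)benzyl]butane-1,4-dione | O=C(c1ccc(OCc2ccccc2)cc1OCc1ccccc1)[C@@H](Cc1ccc(OCc2ccccc2)cc1)[C@@H](Cc1ccc(OCc2ccccc2)cc1)C(=O)c1ccc(OCc2ccccc2)cc1OCc1ccccc1 | intermediate
12 | meso-(2R,3S)-1,4-bis(2,4-dihydroxyphenyl)-2,3-bis(4-hydroxybenzyl)butane-1,4-dione | O=C(c1ccc(O)cc1O)[C@@H](Cc1ccc(O)cc1)[C@@H](Cc1ccc(O)cc1)C(=O)c1ccc(O)cc1O | target

## Step count and risk

Total step count: 6. Longest linear sequence: 6 steps (1 to 12); the route is linear, with aldehyde 4 entering in step 2.

**Step 4 (key step).** The most likely failure is oxidation without coupling. The oxidized α-carbon carries a benzylic CH2, so α-chlorination followed by loss of HCl, or direct dehydrogenation, would return chalcone 6. In addition, proton transfer from product 9 (still α-acidic) to enolate 8 would stall conversion and expose 9 to over-oxidation. The fallback builds the C2–C3 bond before the benzyl groups are present, where no β-hydrogen exists. It sets out from 3, which is deprotonated with LiN(iPr)2 and oxidized with CuCl2 to 1,4-bis[2,4-bis(benzyloxy)phenyl]butane-1,4-dione F1. F1 is then deprotonated twice with LiN(iPr)2 in THF and alkylated at both α-carbons with 4-(benzyloxy)benzyl bromide, which returns to the route at 9.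

**Step 5.** What may go wrong is failure of the selective crystallization: the hexabenzyl ether may oil out, the racemic form may crystallize instead, or epimerization at the hindered methines may be slow compared with crystal growth. The identity of the solid would be checked by chromatography on a chiral stationary phase (one peak for meso, two for the racemate) or by X-ray diffraction. The fallback replaces crystallization control by separation and recycling. It sets out from 9, which is equilibrated in homogeneous solution (catalytic DBU, THF) and separated by chromatography into 11 and the racemic (2R*,3R*) diastereomer F2. F2 is returned to the equilibration until it is consumed, and the route is rejoined at 11.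

**Step 6.** The risks are incomplete cleavage of six ethers on a poorly soluble substrate, and at long reaction times reduction of the benzylic ketones or hydrogenolysis of the resulting alcohols. The fallback is a non-reductive debenzylation from 11 with BCl3 and pentamethylbenzene as cation scavenger in CH2Cl2 at −78 °C; the low temperature should keep the 1,4-diketone from cyclizing. It returns at 12 and makes no new compound (F0).

**Step 3.** The risk is slow hydrogenation of the conjugated, electron-rich enone at the homogeneous rhodium catalyst, or onset of carbonyl reduction under forcing conditions. The fallback bypasses chalcone 6: from 3, deprotonation with LiN(iPr)2 and C-alkylation with a deficit of 4-(benzyloxy)benzyl bromide (inverse addition to limit dialkylation) gives 7 directly. It makes no new compound (F0).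

## Further compounds

F1 | step 4 | 1,4-bis[2,4-bis(benzyloxy)phenyl]butane-1,4-dione | O=C(CCC(=O)c1ccc(OCc2ccccc2)cc1OCc1ccccc1)c1ccc(OCc2ccccc2)cc1OCc1ccccc1
F2 | step 5 | racemic (2R*,3R*)-1,4-bis[2,4-bis(benzyloxy)phenyl]-2,3-bis[4-(benzyloxy)benzyl]butane-1,4-dione, (2S,3S) enantiomer drawn | O=C(c1ccc(OCc2ccccc2)cc1OCc1ccccc1)[C@@H](Cc1ccc(OCc2ccccc2)cc1)[C@H](Cc1ccc(OCc2ccccc2)cc1)C(=O)c1ccc(OCc2ccccc2)cc1OCc1ccccc1
F0 | step 6 | none | none
F0 | step 3 | none | none
A1 | alternative 1 | 2-bromo-1-[2,4-bis(benzyloxy)phenyl]-3-[4-(benzyloxy)phenyl]propan-1-one (racemic) | O=C(C(Br)Cc1ccc(OCc2ccccc2)cc1)c1ccc(OCc2ccccc2)cc1OCc1ccccc1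
A2 | alternative 2 | 2,4-bis(benzyloxy)benzaldehyde | O=Cc1ccc(OCc2ccccc2)cc1OCc1ccccc1
A3 | alternative 2 | (E)-1-[2,4-bis(benzyloxy)phenyl]-2-[4-(benzyloxy)benzyl]-4-[4-(benzyloxy)phenyl]but-2-en-1-one | O=C(c1ccc(OCc2ccccc2)cc1OCc1ccccc1)/C(Cc1ccc(OCc2ccccc2)cc1)=C/Cc1ccc(OCc2ccccc2)cc1
A4 | alternative 3 | 3,4-bis(4-methoxybenzyl)furan-2,5-dione | O=C1OC(=O)C(Cc2ccc(OC)cc2)=C1Cc1ccc(OC)cc1
A5 | alternative 3 | cis-(3R,4S)-3,4-bis(4-methoxybenzyl)dihydrofuran-2,5-dione (meso) | O=C1OC(=O)[C@@H](Cc2ccc(OC)cc2)[C@H]1Cc1ccc(OC)cc1
A6 | alternative 3 | meso-(2R,3S)-1,4-bis(2,4-dimethoxyphenyl)-2,3-bis(4-methoxybenzyl)butane-1,4-dione | O=C(c1ccc(OC)cc1OC)[C@@H](Cc1ccc(OC)cc1)[C@@H](Cc1ccc(OC)cc1)C(=O)c1ccc(OC)cc1OC
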